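**Strategy.** The aryl ether is not made by substitution. The benzene ring of the second chromone (C4a′, C5′, C6′, C7′, C8′, C8a′) is instead built on the C5 oxygen by a Dötz benzannulation. The C5 oxygen is the alkoxy group of a chromium carbene that also carries a 1-(methoxymethoxy)vinyl group. Reaction with a 5-ethynylisoxazole and one CO ligand closes the ring with O–C6′ para to the new C8a′ hydroxyl and ortho to the C7′ oxygen, which is the pattern of the target. The precursor is the acetonide- and silyl-protected tetrahydrochromone from (−)-shikimic acid, bound through O5 to Cr(CO)5. Isoxazole cleavage and acid then close the second pyranone and deprotect.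

Key step: step 14

Remark: chromone numbering is used (primes for the aryl chromone), carbonyl ligands are written Cr=C=O in the SMILES, methoxymethyl vinyl ether is taken as purchasable, and the gaseous diyne is replaced by its bench-stable bis-silyl derivative.

**Step 1**
Reactants: 1 (−)-shikimic acid
Product: 3 methyl (3R,4S,5R)-5-hydroxy-3,4-(isopropylidenedioxy)cyclohex-1-ene-1-carboxylate, via methyl shikimate 2 (not isolated)
Conditions: MeOH, CSA (cat.), reflux; evaporate; Me2C(OMe)2, acetone, rt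
Reagents that add atoms: methanol, CO; 2,2-dimethoxypropane, COC(C)(C)OC
Why: Fischer esterification followed by thermodynamic ketalisation of the only cis-1,2-diol (O3/O4) should give the dioxolane and leave the C5 hydroxyl free, with no stereocentre touched.

**Step 2**
Reactants: 3 methyl (3R,4S,5R)-5-hydroxy-3,4-(isopropylidenedioxy)cyclohex-1-ene-1-carboxylate
Product: 5 methyl (3R,4S)-3,4-(isopropylidenedioxy)cyclohexa-1,5-diene-1-carboxylate, via 5-O-triflate 4 (not isolated)
Conditions: Tf2O, pyridine, CH2Cl2, −20 °C; then DBU, 0 °C → rt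
Reagents that add atoms: none
Why: Sulfonylation then anti-periplanar E2 elimination should remove the allylic C6 hydrogen trans to the triflate (the C4 hydrogen is syn to the leaving group and cannot be used), giving the conjugated diene.

**Step 3**
Reactants: 5 methyl (3R,4S)-3,4-(isopropylidenedioxy)cyclohexa-1,5-diene-1-carboxylate
Product: 6 (3R,4S)-N-methoxy-N-methyl-3,4-(isopropylidenedioxy)cyclohexa-1,5-diene-1-carboxamide
Conditions: MeNH(OMe)·HCl, iPrMgCl, THF, −20 → 0 °C
Reagents that add atoms: N,O-dimethylhydroxylamine hydrochloride, CNOC.Cl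
Why: Aminolysis of the ester by the chloromagnesium amide (formation of an N-methoxy-N-methylamide by 1,2-addition–elimination) uses a weakly basic nucleophile that should leave the diene acetonide intact.

**Step 4**
Reactants: 6 (3R,4S)-N-methoxy-N-methyl-3,4-(isopropylidenedioxy)cyclohexa-1,5-diene-1-carboxamide; 7 4-phenylbut-1-yne
Product: 9 1-[(3R,4S)-3,4-(isopropylidenedioxy)cyclohexa-1,5-dien-1-yl]-5-phenylpent-2-yn-1-one, via lithium 4-phenylbut-1-ynide 8 (not isolated)
Conditions: 7, nBuLi, THF, −78 °C; then 6, −78 → −30 °C; AcOH quench at −78 °C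
Reagents that add atoms: none
Why: Weinreb ketone synthesis, in which the chelated tetrahedral adduct holds until the cold acidic quench, so the ynone should form without over-addition or amine addition to the triple bond.

**Step 5**
Reactants: 9 1-[(3R,4S)-3,4-(isopropylidenedioxy)cyclohexa-1,5-dien-1-yl]-5-phenylpent-2-yn-1-one
Product: 10 1-[(3R,4S,5R,6R)-5,6-dihydroxy-3,4-(isopropylidenedioxy)cyclohex-1-en-1-yl]-5-phenylpent-2-yn-1-one
Conditions: OsO4 (2 mol %), NMO, citric acid, tBuOH–H2O, rt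
Reagents that add atoms: N-methylmorpholine N-oxide, C[N+]1([O-])CCOCC1; OsO4 (catalytic oxygen carrier), O=[Os](=O)(=O)=O
Why: Catalytic syn-dihydroxylation should take the electron-richer C5=C6 alkene in preference to the enone alkene and the ynone, entering anti to the allylic C4 oxygen on the convex face of the cis-fused dioxolane, which sets C5 (as in shikimic acid, later C8) and C6, while citric acid keeps the medium too acidic for the new hydroxyl to add to the ynone.

**Step 6**
Reactants: 10 1-[(3R,4S,5R,6R)-5,6-dihydroxy-3,4-(isopropylidenedioxy)cyclohex-1-en-1-yl]-5-phenylpent-2-yn-1-one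
Product: 13 (5S,6R,7S,8S)-8-hydroxy-6,7-(isopropylidenedioxy)-5-[(4-methoxybenzyl)oxy]-2-(2-phenylethyl)-5,6,7,8-tetrahydro-4H-chromen-4-one, via alkynoyl enone 11 (not isolated), via enol diketone 12 (not isolated)
Conditions: MnO2 (activated, excess), CH2Cl2, rt; filter; then PMBOH (3 equiv), Et3N (0.2 equiv), CH2Cl2, 0 °C → rt
Reagents that add atoms: 4-methoxybenzyl alcohol, COc1ccc(CO)cc1
Why: MnO2 should oxidise only the allylic hydroxyl to the doubly activated 2-alkynoyl enone, PMB alcohol then adds by oxa-Michael reaction to the ring β-carbon anti to the neighbouring dioxolane oxygen (setting C5 as S, trans to O6), and the enolised β-diketone closes on the ynone by 6-endo-dig oxa-Michael addition to the γ-pyranone, which takes the adduct out of the retro-Michael equilibrium.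

**Step 7**
Reactants: 13 (5S,6R,7S,8S)-8-hydroxy-6,7-(isopropylidenedioxy)-5-[(4-methoxybenzyl)oxy]-2-(2-phenylethyl)-5,6,7,8-tetrahydro-4H-chromen-4-one
Product: 14 (5S,6R,7R,8S)-8-(tert-butyldimethylsilyloxy)-6,7-(isopropylidenedioxy)-5-[(4-methoxybenzyl)oxy]-2-(2-phenylethyl)-5,6,7,8-tetrahydro-4H-chromen-4-one
Conditions: TBSOTf, 2,6-lutidine, CH2Cl2, −40 → 0 °C
Reagents that add atoms: tert-butyldimethylsilyl trifluoromethanesulfonate, CC(C)(C)[Si](C)(C)OS(=O)(=O)C(F)(F)F
Why: Silyl ether formation at the only free hydroxyl with a silyl triflate and a hindered base, with no stereocentre affected.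

**Step 8**
Reactants: 14 (5S,6R,7R,8S)-8-(tert-butyldimethylsilyloxy)-6,7-(isopropylidenedioxy)-5-[(4-methoxybenzyl)oxy]-2-(2-phenylethyl)-5,6,7,8-tetrahydro-4H-chromen-4-one
Product: 15 (5S,6R,7R,8S)-8-(tert-butyldimethylsilyloxy)-5-hydroxy-6,7-(isopropylidenedioxy)-2-(2-phenylethyl)-5,6,7,8-tetrahydro-4H-chromen-4-one
Conditions: DDQ, CH2Cl2–pH 7 buffer, 0 °C → rt
Reagents that add atoms: none
Why: Oxidative cleavage of the p-methoxybenzyl ether by DDQ (hydride abstraction, then hydrolysis of the oxocarbenium ion) should free the C5 hydroxyl while silyl ether, acetonide and pyranone are inert.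

**Step 9**
Reactants: 16 methoxymethyl vinyl ether; 17 chromium hexacarbonyl
Product: 20 tetramethylammonium pentacarbonyl[2-(methoxymethoxy)acryloyl]chromate, via 1-(methoxymethoxy)vinyllithium 18 (not isolated), via lithium acylchromate 19 (not isolated)
Conditions: sBuLi, THF, −78 °C; Cr(CO)6, THF, −78 °C → rt; then Me4NBr, H2O (degassed)
Reagents that add atoms: tetramethylammonium bromide, C[N+](C)(C)C.[Br-]
Why: α-Lithiation of the enol ether and addition of the vinyllithium to a CO ligand (first half of the alkoxycarbene synthesis) give the acylchromate, which cation exchange should deliver as a storable salt.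

**Step 10**
Reactants: 15 (5S,6R,7R,8S)-8-(tert-butyldimethylsilyloxy)-5-hydroxy-6,7-(isopropylidenedioxy)-2-(2-phenylethyl)-5,6,7,8-tetrahydro-4H-chromen-4-one; 20 tetramethylammonium pentacarbonyl[2-(methoxymethoxy)acryloyl]chromate
Product: 22 pentacarbonyl{[(5S,6R,7R,8S)-8-(tert-butyldimethylsilyloxy)-6,7-(isopropylidenedioxy)-4-oxo-2-(2-phenylethyl)-5,6,7,8-tetrahydro-4H-chromen-5-yl]oxy}[1-(methoxymethoxy)vinyl]carbenechromium, via acetoxycarbene complex 21 (not isolated)
Conditions: 20 (2 equiv), AcBr (1.9 equiv), CH2Cl2, −40 °C; then 15, −40 → −15 °C; chromatography under Ar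
Reagents that add atoms: none
Why: O-Acylation of the acylchromate gives the acyloxycarbene, whose carbene carbon should undergo addition–elimination by the C5 hydroxyl (alkoxy-for-acyloxy exchange, known for secondary alcohols), so the C5–O bond is untouched and C5 stays S.

**Step 11**
Reactants: 23 3-phenylpropanal
Product: 24 3-phenylpropanal oxime
Conditions: NH2OH·HCl, NaOAc, EtOH–H2O, rt
Reagents that add atoms: hydroxylamine hydrochloride, NO.Cl
Why: Oxime formation by condensation, the E/Z composition being irrelevant for the next step.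

**Step 12**
Reactants: 25 1,4-bis(trimethylsilyl)buta-1,3-diyne
Product: 27 (trimethylsilyl)buta-1,3-diyne, via lithium 4-(trimethylsilyl)buta-1,3-diynide 26 (not isolated)
Conditions: MeLi·LiBr, Et2O, rt; then aq. NH4Cl, 0 °C; kept as a dried ether solution
Reagents that add atoms: none
Why: Nucleophilic cleavage of one C–Si bond by methyllithium (monodesilylation) gives the lithium diynide, which protonation should convert into the terminal diyne.

**Step 13**
Reactants: 24 3-phenylpropanal oxime; 27 (trimethylsilyl)buta-1,3-diyne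
Product: 31 5-ethynyl-3-(2-phenylethyl)isoxazole, via hydroximoyl chloride 28 (not isolated), via nitrile oxide 29 (not isolated), via silylethynyl isoxazole 30 (not isolated)
Conditions: NCS, DMF, rt; then 27 (2 equiv), Et3N (slow addition), Et2O, 0 °C → rt; then K2CO3 (cat.), MeOH, rt
Reagents that add atoms: none
Why: Chlorination of the oxime, dehydrochlorination to the nitrile oxide and regioselective (3+2) dipolar cycloaddition to the terminal alkyne (oxygen to the substituted carbon) should give the 3,5-disubstituted isoxazole, and methanolysis then removes the alkynyl silane.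

**Step 14**
Reactants: 22 pentacarbonyl{[(5S,6R,7R,8S)-8-(tert-butyldimethylsilyloxy)-6,7-(isopropylidenedioxy)-4-oxo-2-(2-phenylethyl)-5,6,7,8-tetrahydro-4H-chromen-5-yl]oxy}[1-(methoxymethoxy)vinyl]carbenechromium; 31 5-ethynyl-3-(2-phenylethyl)isoxazole
Product: 33 (5S,6R,7R,8S)-8-(tert-butyldimethylsilyloxy)-5-{4-hydroxy-2-(methoxymethoxy)-5-[3-(2-phenylethyl)isoxazol-5-yl]phenoxy}-6,7-(isopropylidenedioxy)-2-(2-phenylethyl)-5,6,7,8-tetrahydro-4H-chromen-4-one, via tricarbonylchromium arene complex 32 (not isolated)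
Conditions: 31 (2 equiv), THF (degassed), 55 °C, Ar; then air, Et2O, daylight, rt
Reagents that add atoms: none
Why: Thermal loss of one cis CO ligand from 22 lets the terminal alkyne insert into the Cr=C bond with its CH terminus bonded to the carbene carbon (C6′–C5′); CO insertion then gives an η4-vinylketene (C4a′–C8a′), which closes onto the CH2 terminus of the MOM-oxyvinyl group (C8a′–C8′) and tautomerises to the phenol, held on Cr(CO)3 until air releases it. The closest known reaction is the Dötz benzannulation of alkenyl(alkoxy)carbene chromium complexes, including α-alkoxyalkenyl complexes made from lithiated enol ethers, with terminal alkynes. The single new ring, benzene ring C4a′–C5′–C6′–C7′–C8′–C8a′, is closed by 6π-electrocyclisation of the dienylketene, the ketene carbon becoming C8a′. No stereocentre is formed, and because the C5–O bond is neither made nor broken C5 stays S and the other three centres are remote. The step needs regioselective alkyne insertion (isoxazolyl next to the new hydroxyl), secured by the size difference between H and the heteroaryl group of a terminal alkyne, and phenol formation rather than cyclopentannulation or furan formation, which alkoxy on chromium in THF and the unsubstituted vinyl terminus favour.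

**Step 15**
Reactants: 33 (5S,6R,7R,8S)-8-(tert-butyldimethylsilyloxy)-5-{4-hydroxy-2-(methoxymethoxy)-5-[3-(2-phenylethyl)isoxazol-5-yl]phenoxy}-6,7-(isopropylidenedioxy)-2-(2-phenylethyl)-5,6,7,8-tetrahydro-4H-chromen-4-one
Product: 34 (5S,6R,7R,8S)-5-{5-[(Z)-3-amino-5-phenylpent-2-enoyl]-4-hydroxy-2-(methoxymethoxy)phenoxy}-8-(tert-butyldimethylsilyloxy)-6,7-(isopropylidenedioxy)-2-(2-phenylethyl)-5,6,7,8-tetrahydro-4H-chromen-4-one
Conditions: Mo(CO)6, MeCN–H2O, 80 °C
Reagents that add atoms: none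
Why: Reductive cleavage of the isoxazole N–O bond by Mo(CO)6 and water should give the hydrogen-bonded Z β-amino enone under neutral conditions that spare silyl ether, acetals and pyranone.

**Step 16**
Reactants: 34 (5S,6R,7R,8S)-5-{5-[(Z)-3-amino-5-phenylpent-2-enoyl]-4-hydroxy-2-(methoxymethoxy)phenoxy}-8-(tert-butyldimethylsilyloxy)-6,7-(isopropylidenedioxy)-2-(2-phenylethyl)-5,6,7,8-tetrahydro-4H-chromen-4-one
Product: 36 (5S,6S,7R,8S)-6,7,8-trihydroxy-5-{[7-hydroxy-4-oxo-2-(2-phenylethyl)-4H-chromen-6-yl]oxy}-2-(2-phenylethyl)-5,6,7,8-tetrahydro-4H-chromen-4-one, via protected bis-chromone 35 (not isolated)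
Conditions: 3 M aq. HCl–THF (1:1), rt → 40 °C
Reagents that add atoms: none
Why: Acid should drive conjugate addition of the phenol to the protonated enaminone with loss of ammonia (chromone closure by addition–elimination) and then hydrolyse acetonide, MOM acetal and silyl ether, while protonation of both pyranones disfavours ionisation of the C5–O bond so that no stereocentre changes.

**Compound list**

1 | (−)-shikimic acid | OC(=O)C1=C[C@@H](O)[C@@H](O)[C@H](O)C1 | starting material
2 | methyl shikimate | COC(=O)C1=C[C@@H](O)[C@@H](O)[C@H](O)C1 | intermediate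
3 | methyl (3R,4S,5R)-5-hydroxy-3,4-(isopropylidenedioxy)cyclohex-1-ene-1-carboxylate | COC(=O)C1=C[C@@H](OC(C)(C)O2)[C@@H]2[C@H](O)C1 | intermediate
4 | 5-O-trifluoromethanesulfonate of 3, configuration unchanged | COC(=O)C1=C[C@@H](OC(C)(C)O2)[C@@H]2[C@H](OS(=O)(=O)C(F)(F)F)C1 | intermediate
5 | methyl (3R,4S)-3,4-(isopropylidenedioxy)cyclohexa-1,5-diene-1-carboxylate | COC(=O)C1=C[C@@H](OC(C)(C)O2)[C@@H]2C=C1 | intermediate
6 | (3R,4S)-N-methoxy-N-methyl-3,4-(isopropylidenedioxy)cyclohexa-1,5-diene-1-carboxamide | CON(C)C(=O)C1=C[C@@H](OC(C)(C)O2)[C@@H]2C=C1 | intermediate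
7 | 4-phenylbut-1-yne | C#CCCc1ccccc1 | starting material
8 | lithium 4-phenylbut-1-ynide | [Li]C#CCCc1ccccc1 | intermediate
9 | 1-[(3R,4S)-3,4-(isopropylidenedioxy)cyclohexa-1,5-dien-1-yl]-5-phenylpent-2-yn-1-one | O=C(C#CCCc1ccccc1)C1=C[C@@H](OC(C)(C)O2)[C@@H]2C=C1 | intermediate
10 | 1-[(3R,4S,5R,6R)-5,6-dihydroxy-3,4-(isopropylidenedioxy)cyclohex-1-en-1-yl]-5-phenylpent-2-yn-1-one (diol cis, on the face opposite the dioxolane) | O=C(C#CCCc1ccccc1)C1=C[C@@H](OC(C)(C)O2)[C@@H]2[C@H](O)[C@@H]1O | intermediate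
11 | 6-hydroxy-4,5-(isopropylidenedioxy)-2-(5-phenylpent-2-ynoyl)cyclohex-2-en-1-one (hydroxyl trans to the neighbouring dioxolane oxygen) | O=C(C#CCCc1ccccc1)C1=C[C@@H](OC(C)(C)O2)[C@@H]2[C@H](O)C1=O | intermediate
12 | enol of 6-hydroxy-4,5-(isopropylidenedioxy)-3-[(4-methoxybenzyl)oxy]-2-(5-phenylpent-2-ynoyl)cyclohexan-1-one (PMB ether trans to the neighbouring dioxolane oxygen) | OC2=C(C(=O)C#CCCc1ccccc1)[C@H](OCc1ccc(OC)cc1)[C@@H](OC(C)(C)O3)[C@@H]3[C@@H]2O | intermediate
13 | (5S,6R,7S,8S)-8-hydroxy-6,7-(isopropylidenedioxy)-5-[(4-methoxybenzyl)oxy]-2-(2-phenylethyl)-5,6,7,8-tetrahydro-4H-chromen-4-one | O=c1cc(CCc2ccccc2)oc2c1[C@H](OCc1ccc(OC)cc1)[C@@H](OC(C)(C)O3)[C@@H]3[C@@H]2O | intermediate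
14 | (5S,6R,7R,8S)-8-(tert-butyldimethylsilyloxy)-6,7-(isopropylidenedioxy)-5-[(4-methoxybenzyl)oxy]-2-(2-phenylethyl)-5,6,7,8-tetrahydro-4H-chromen-4-one | O=c1cc(CCc2ccccc2)oc2c1[C@H](OCc1ccc(OC)cc1)[C@@H](OC(C)(C)O3)[C@@H]3[C@@H]2O[Si](C)(C)C(C)(C)C | intermediate
15 | (5S,6R,7R,8S)-8-(tert-butyldimethylsilyloxy)-5-hydroxy-6,7-(isopropylidenedioxy)-2-(2-phenylethyl)-5,6,7,8-tetrahydro-4H-chromen-4-one | O=c1cc(CCc2ccccc2)oc2c1[C@H](O)[C@@H](OC(C)(C)O3)[C@@H]3[C@@H]2O[Si](C)(C)C(C)(C)C | intermediate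
16 | methoxymethyl vinyl ether | C=COCOC | starting material
17 | chromium hexacarbonyl | O=C=[Cr](=C=O)(=C=O)(=C=O)(=C=O)=C=O | starting material
18 | 1-(methoxymethoxy)vinyllithium | [Li]C(=C)OCOC | intermediate
19 | lithium pentacarbonyl[2-(methoxymethoxy)acryloyl]chromate | [Li+].[O-]C(C(=C)OCOC)=[Cr](=C=O)(=C=O)(=C=O)(=C=O)=C=O | intermediate
20 | tetramethylammonium pentacarbonyl[2-(methoxymethoxy)acryloyl]chromate | C[N+](C)(C)C.[O-]C(C(=C)OCOC)=[Cr](=C=O)(=C=O)(=C=O)(=C=O)=C=O | intermediate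
21 | pentacarbonyl{acetoxy[1-(methoxymethoxy)vinyl]carbene}chromium | CC(=O)OC(C(=C)OCOC)=[Cr](=C=O)(=C=O)(=C=O)(=C=O)=C=O | intermediate
22 | pentacarbonyl{[(5S,6R,7R,8S)-8-(tert-butyldimethylsilyloxy)-6,7-(isopropylidenedioxy)-4-oxo-2-(2-phenylethyl)-5,6,7,8-tetrahydro-4H-chromen-5-yl]oxy}[1-(methoxymethoxy)vinyl]carbenechromium | O=c1cc(CCc2ccccc2)oc2c1[C@H](OC(C(=C)OCOC)=[Cr](=C=O)(=C=O)(=C=O)(=C=O)=C=O)[C@@H](OC(C)(C)O3)[C@@H]3[C@@H]2O[Si](C)(C)C(C)(C)C | intermediate
23 | 3-phenylpropanal | O=CCCc1ccccc1 | starting material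
24 | 3-phenylpropanal oxime (E/Z mixture) | ON=CCCc1ccccc1 | intermediate
25 | 1,4-bis(trimethylsilyl)buta-1,3-diyne | C[Si](C)(C)C#CC#C[Si](C)(C)C | starting material
26 | lithium 4-(trimethylsilyl)buta-1,3-diynide | [Li]C#CC#C[Si](C)(C)C | intermediate
27 | (trimethylsilyl)buta-1,3-diyne | C#CC#C[Si](C)(C)C | intermediate
28 | N-hydroxy-3-phenylpropanimidoyl chloride | ON=C(Cl)CCc1ccccc1 | intermediate
29 | 3-phenylpropanenitrile oxide | [O-][N+]#CCCc1ccccc1 | intermediate
30 | 3-(2-phenylethyl)-5-[(trimethylsilyl)ethynyl]isoxazole | C[Si](C)(C)C#Cc1cc(CCc2ccccc2)no1 | intermediate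
31 | 5-ethynyl-3-(2-phenylethyl)isoxazole | C#Cc1cc(CCc2ccccc2)no1 | intermediate
32 | tricarbonylchromium complex of 33, η6-bound to the new benzene ring | O=c1cc(CCc2ccccc2)oc2c1[C@H](Oc1cc(-c3cc(CCc4ccccc4)no3)c(O)cc1OCOC)[C@@H](OC(C)(C)O3)[C@@H]3[C@@H]2O[Si](C)(C)C(C)(C)C.O=C=[Cr](=C=O)=C=O | intermediate
33 | (5S,6R,7R,8S)-8-(tert-butyldimethylsilyloxy)-5-{4-hydroxy-2-(methoxymethoxy)-5-[3-(2-phenylethyl)isoxazol-5-yl]phenoxy}-6,7-(isopropylidenedioxy)-2-(2-phenylethyl)-5,6,7,8-tetrahydro-4H-chromen-4-one | O=c1cc(CCc2ccccc2)oc2c1[C@H](Oc1cc(-c3cc(CCc4ccccc4)no3)c(O)cc1OCOC)[C@@H](OC(C)(C)O3)[C@@H]3[C@@H]2O[Si](C)(C)C(C)(C)C | intermediate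
34 | (5S,6R,7R,8S)-5-{5-[(Z)-3-amino-5-phenylpent-2-enoyl]-4-hydroxy-2-(methoxymethoxy)phenoxy}-8-(tert-butyldimethylsilyloxy)-6,7-(isopropylidenedioxy)-2-(2-phenylethyl)-5,6,7,8-tetrahydro-4H-chromen-4-one | O=c1cc(CCc2ccccc2)oc2c1[C@H](Oc1cc(C(=O)/C=C(\N)CCc3ccccc3)c(O)cc1OCOC)[C@@H](OC(C)(C)O3)[C@@H]3[C@@H]2O[Si](C)(C)C(C)(C)C | intermediate
35 | (5S,6R,7R,8S)-8-(tert-butyldimethylsilyloxy)-6,7-(isopropylidenedioxy)-5-{[7-(methoxymethoxy)-4-oxo-2-(2-phenylethyl)-4H-chromen-6-yl]oxy}-2-(2-phenylethyl)-5,6,7,8-tetrahydro-4H-chromen-4-one | O=c1cc(CCc2ccccc2)oc2c1[C@H](Oc1cc3c(=O)cc(CCc4ccccc4)oc3cc1OCOC)[C@@H](OC(C)(C)O3)[C@@H]3[C@@H]2O[Si](C)(C)C(C)(C)C | intermediate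
36 | (5S,6S,7R,8S)-6,7,8-trihydroxy-5-{[7-hydroxy-4-oxo-2-(2-phenylethyl)-4H-chromen-6-yl]oxy}-2-(2-phenylethyl)-5,6,7,8-tetrahydro-4H-chromen-4-one (CNP0248258.1) | O=c1cc(CCc2ccccc2)oc2c1[C@H](Oc1cc3c(=O)cc(CCc4ccccc4)oc3cc1O)[C@@H](O)[C@@H](O)[C@@H]2O | target

**Count.** Total: 16 steps. Longest linear sequence: 12 steps (steps 1–8, 10, 14, 15, 16, from 1 to 36).

**Steps most likely to fail**

Step 14. The electron-poor, nitrogen-bearing alkyne may insert slowly or with eroded regiocontrol, so that thermal decay of the hindered carbene complex (loss of the C5 alkoxy fragment, carbene coupling) overtakes benzannulation. The fallback sets out from 22 and builds the heterocycle after the ring. Benzannulation of 22 with the silyl diyne 27 (THF, 50 °C; then air), in which the alkynyl group acts as the large substituent, should give through the tricarbonylchromium arene complex F1 the 2-[(trimethylsilyl)ethynyl]phenol F2. K2CO3 in MeOH would then give the 2-ethynylphenol F3. Dipolar cycloaddition of nitrile oxide 29 (from 24 through 28, NCS then Et3N) to its terminal alkyne comes back to the route at 33.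

Step 6. On MnO2 the cis-diol may undergo glycol cleavage, and the allylic hydroxyl of 10 may add to the ynone before it is oxidised. The unprotected hydroxy enone 11 may also oligomerise or lose the dioxolane oxygen by base-induced elimination before PMB alcohol adds. The fallback sets out from 10 and differentiates the diol first. TBSCl and imidazole in DMF should silylate the C5 hydroxyl, since the C6 hydroxyl is hydrogen-bonded to the ynone carbonyl and flanked by the acyl group, to give the mono-silyl ether F4. Dess–Martin periodinane would then give the silylated alkynoyl enone F5, which carries no free hydroxyl. PMB alcohol with catalytic Et3N would pass through the silylated enol diketone F6 and close to the pyranone, coming back to the route at 14 with step 7 omitted.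

Step 10. The hindered, hydrogen-bonded C5 hydroxyl may attack the acetyl carbonyl of 21 instead of the carbene carbon (acetyl transfer), or react more slowly than 21 decays. The fallback sets out from 20 and replaces acyl activation by thermodynamic alkoxy exchange. O-Methylation with Me3OBF4 should give the stable methoxycarbene complex F7. Treatment of excess F7 with the lithium alkoxide of 15 (nBuLi, THF, −78 °C → 0 °C) would exchange methoxide for the C5 alkoxide by addition–elimination at the carbene carbon, coming back to the route at 22.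

**Further compounds**

F1 | step 14 | tricarbonylchromium complex of F2, η6-bound to the new benzene ring | O=c1cc(CCc2ccccc2)oc2c1[C@H](Oc1cc(C#C[Si](C)(C)C)c(O)cc1OCOC)[C@@H](OC(C)(C)O3)[C@@H]3[C@@H]2O[Si](C)(C)C(C)(C)C.O=C=[Cr](=C=O)=C=O
F2 | step 14 | (5S,6R,7R,8S)-8-(tert-butyldimethylsilyloxy)-5-{4-hydroxy-2-(methoxymethoxy)-5-[(trimethylsilyl)ethynyl]phenoxy}-6,7-(isopropylidenedioxy)-2-(2-phenylethyl)-5,6,7,8-tetrahydro-4H-chromen-4-one | O=c1cc(CCc2ccccc2)oc2c1[C@H](Oc1cc(C#C[Si](C)(C)C)c(O)cc1OCOC)[C@@H](OC(C)(C)O3)[C@@H]3[C@@H]2O[Si](C)(C)C(C)(C)C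
F3 | step 14 | (5S,6R,7R,8S)-8-(tert-butyldimethylsilyloxy)-5-[5-ethynyl-4-hydroxy-2-(methoxymethoxy)phenoxy]-6,7-(isopropylidenedioxy)-2-(2-phenylethyl)-5,6,7,8-tetrahydro-4H-chromen-4-one | O=c1cc(CCc2ccccc2)oc2c1[C@H](Oc1cc(C#C)c(O)cc1OCOC)[C@@H](OC(C)(C)O3)[C@@H]3[C@@H]2O[Si](C)(C)C(C)(C)C
F4 | step 6 | 5-O-tert-butyldimethylsilyl ether of diol 10 (C6 hydroxyl free) | O=C(C#CCCc1ccccc1)C1=C[C@@H](OC(C)(C)O2)[C@@H]2[C@H](O[Si](C)(C)C(C)(C)C)[C@@H]1O
F5 | step 6 | 6-(tert-butyldimethylsilyloxy)-4,5-(isopropylidenedioxy)-2-(5-phenylpent-2-ynoyl)cyclohex-2-en-1-one (silyl ether trans to the neighbouring dioxolane oxygen) | O=C(C#CCCc1ccccc1)C1=C[C@@H](OC(C)(C)O2)[C@@H]2[C@H](O[Si](C)(C)C(C)(C)C)C1=O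
F6 | step 6 | 8-O-tert-butyldimethylsilyl ether of enol diketone 12 | OC2=C(C(=O)C#CCCc1ccccc1)[C@H](OCc1ccc(OC)cc1)[C@@H](OC(C)(C)O3)[C@@H]3[C@@H]2O[Si](C)(C)C(C)(C)C
F7 | step 10 | pentacarbonyl{methoxy[1-(methoxymethoxy)vinyl]carbene}chromium | COC(C(=C)OCOC)=[Cr](=C=O)(=C=O)(=C=O)(=C=O)=C=O
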